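**Retrosynthetic overview**

1. The strategy rests on the quaternary spiro carbon C4, shared by the cyclopentane (C1 bears the triene, C2, C3, C4, C5 = CHOH) and the cyclohexane (C4, C6 = CH–hydroxypropyl, C7 = alkylidene carbon, C8, C9, C10 = C(Me)OH). C4 is carried as the tertiary ring C–H of a trans-4,6-disubstituted cyclohexane whose C4 arm ends, five atoms away, in a carbon that becomes an alkylidene carbene.
2. Endgame: enal by MnO2; acetate and silyl ethers last. The trans C1–H/C5–OH pair comes from Pd/formate hydrogenolysis (inversion at C1) of an alkenyl epoxide. Cb=CH2 is made by Wittig reaction and Cb–Cc by adding a (1E,3Z)-dienyllithium to an epoxy aldehyde obtained by Sharpless epoxidation.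
3. Key disconnection: C4–C5, by 1,5 C–H insertion of the alkylidene carbene from chloroalkene 27; this closes the cyclopentene, the second ring.
4. Cyclohexane substituents: C7=Cx by carbonylation of a tetrasubstituted enol triflate formed when the C6 arm is added as a cuprate to an acetylcyclohexene; the C4 arm by cuprate addition anti to OSiEt3 on (S)-4-methyl-4-silyloxycyclohexenone.
5. The cyclohexane ring comes first, from 4-methylanisole (Birch reduction); C10 is set by Shi epoxidation and selenoxide elimination.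

Key step: step 18

Remark 1: the atom labels C1–C10, Cb (carbon on C1) and Cx (exocyclic alkene carbon) defined above are used throughout; they are not IUPAC locants.
Remark 2: the second substituent of the carbene carbon is CH2OSiEt3, not CH3. A vinylic methyl could later only be oxidised by allylic oxidation, which would prefer the ring CH2 and would not distinguish the two alkenes. The silyloxymethyl group has no C–H or O–Si bond in 1,5 reach and gives the allylic alcohol needed for a directed epoxidation.
Remark 3: chloroalkene 27 is used as an E/Z mixture and carbinol 43 as a mixture of epimers; both elements disappear in the following step (18 and 26).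
Remark 4: any minor enantiomer from step 3 should become a separable diastereomer in the reagent-controlled step 20.

**Route**

Step 1
Reactants: 1 4-methylanisole
Product: 2 1-methoxy-4-methylcyclohexa-1,4-diene
Conditions: Li, NH3(l), t-BuOH, THF, −78 → −33 °C
Reagents that add atoms: none
Why: Birch reduction (dissolving-metal 1,4-reduction) of the anisole should give the unconjugated diene with the enol ether and the methyl-bearing alkene in place.

Step 2
Reactants: 2 1-methoxy-4-methylcyclohexa-1,4-diene
Product: 3 8-methyl-1,4-dioxaspiro[4.5]dec-7-ene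
Conditions: HOCH2CH2OH, p-TsOH (cat.), CH2Cl2, rt
Reagents that add atoms: ethylene glycol, OCCO
Why: Acid-catalysed acetalisation of the enol ether (acetal exchange) should trap the ketone as the dioxolane while the trisubstituted alkene stays out of conjugation.

Step 3
Reactants: 3 8-methyl-1,4-dioxaspiro[4.5]dec-7-ene
Product: 4 (1R,6S)-6-methyl-7-oxabicyclo[4.1.0]heptan-3-one ethylene acetal
Conditions: Shi ketone (D-fructose-derived, 30 mol%), Oxone, K2CO3, Bu4NHSO4, MeCN/DMM/aq. buffer (pH 10.5), 0 °C
Reagents that add atoms: potassium peroxymonosulfate (Oxone), [K+].[O-]S(=O)(=O)OO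
Why: Shi asymmetric epoxidation (chiral dioxirane, spiro transition state) of the trisubstituted cyclohexene should deliver oxygen to the olefin face that 1-phenylcyclohexene uses with this ketone, which makes the methyl-bearing carbon S and so sets C10 and the absolute series.

Step 4
Reactants: 4 (1R,6S)-6-methyl-7-oxabicyclo[4.1.0]heptan-3-one ethylene acetal
Product: 7 (S)-8-methyl-1,4-dioxaspiro[4.5]dec-6-en-8-ol, via hydroxy selenide 5 (not isolated), via selenoxide 6 (not isolated)
Conditions: (PhSe)2, NaBH4, EtOH, reflux; then H2O2 (30%), THF, 0 °C → rt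
Reagents that add atoms: none
Why: Opening of the epoxide by phenylselenolate at the less substituted carbon (SN2, inversion), oxidation and selenoxide syn-elimination, which can only use the CH2 next to the acetal because C10 has no hydrogen, should give the tertiary allylic alcohol with the C10–O bond untouched.

Step 5
Reactants: 7 (S)-8-methyl-1,4-dioxaspiro[4.5]dec-6-en-8-ol
Product: 8 (S)-4-hydroxy-4-methylcyclohex-2-en-1-one
Conditions: PPTS (cat.), acetone/H2O, rt
Reagents that add atoms: water, O
Why: Mild acid hydrolysis of the allylic dioxolane should release the conjugated enone without ionising the tertiary allylic alcohol.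

Step 6
Reactants: 8 (S)-4-hydroxy-4-methylcyclohex-2-en-1-one
Product: 9 (S)-4-methyl-4-(triethylsilyloxy)cyclohex-2-en-1-one
Conditions: TESOTf, 2,6-lutidine, CH2Cl2, −78 → 0 °C
Reagents that add atoms: triethylsilyl trifluoromethanesulfonate, CC[Si](CC)(CC)OS(=O)(=O)C(F)(F)F
Why: Silylation of the tertiary alcohol with the silyl triflate should give the ether whose bulk and C–O dipole steer the conjugate addition that follows.

Step 7
Reactants: 9 (S)-4-methyl-4-(triethylsilyloxy)cyclohex-2-en-1-one; 10 2-(2-bromoethyl)-2-methyl-1,3-dioxolane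
Product: 13 (3S,4S)-4-methyl-3-[2-(2-methyl-1,3-dioxolan-2-yl)ethyl]-4-(triethylsilyloxy)cyclohex-1-en-1-yl triflate (ketal arm on C4 anti to OSiEt3), via Grignard reagent 11 (not isolated), via magnesium enolate 12 (not isolated)
Conditions: 10, Mg, THF; CuBr·SMe2 (20 mol%), 9, THF, −78 → −40 °C; then Comins' reagent, −78 °C → rt
Reagents that add atoms: N-(5-chloropyridin-2-yl)bis(trifluoromethanesulfonimide) (Comins' reagent), FC(F)(F)S(=O)(=O)N(c1ccc(Cl)cn1)S(=O)(=O)C(F)(F)F
Why: Copper-catalysed conjugate addition of the Grignard reagent should occur axially and anti to the pseudoaxial silyloxy group on C10 (sets C4, arm cis to methyl), and O-sulfonylation of the regiodefined enolate with Comins' reagent should fix the double bond at C6=C7.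

Step 8
Reactants: 13 enol triflate
Product: 15 1-[(3S,4S)-4-methyl-3-[2-(2-methyl-1,3-dioxolan-2-yl)ethyl]-4-(triethylsilyloxy)cyclohex-1-en-1-yl]ethan-1-one, via ethoxydiene 14 (not isolated)
Conditions: Bu3SnC(OEt)=CH2, Pd(PPh3)4 (5 mol%), LiCl, THF, 65 °C; then 0.5 M HCl, THF, 0 °C (brief)
Reagents that add atoms: tributyl(1-ethoxyvinyl)stannane, CCCC[Sn](CCCC)(CCCC)C(=C)OCC; water, O
Why: Stille coupling of the enol triflate with the 1-ethoxyvinylstannane (acetyl anion equivalent) and brief hydrolysis of the enol ether, far faster than that of the dioxolane, should give the methyl enone.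

Step 9
Reactants: 15 methyl enone; 16 (3-bromopropoxy)(tert-butyl)dimethylsilane
Product: 19 tetrasubstituted (Z)-enol triflate (C7=Cx(CH3)OTf with OTf cis to C6; C6 3-(TBSO)propyl arm trans to the C4 arm), via Grignard reagent 17 (not isolated), via magnesium enolate 18 (not isolated)
Conditions: 16, Mg, THF; CuBr·SMe2 (1.1 equiv), THF/Me2S, 15, −78 → −30 °C; then Comins' reagent, −78 °C → rt
Reagents that add atoms: N-(5-chloropyridin-2-yl)bis(trifluoromethanesulfonimide) (Comins' reagent), FC(F)(F)S(=O)(=O)N(c1ccc(Cl)cn1)S(=O)(=O)C(F)(F)F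
Why: Conjugate addition of the organocopper reagent to the 1-acylcyclohexene should occur axially anti to the pseudoaxial C4 arm (sets C6, trans to C4) through the s-cis enone, whose enolate keeps the acetyl methyl away from the newly branched C6 (allylic 1,3-strain), and O-sulfonylation should freeze this Z geometry in the tetrasubstituted enol triflate.

Step 10
Reactants: 19 tetrasubstituted (Z)-enol triflate
Product: 20 methyl (Z)-2-(cyclohexylidene)propanoate derivative (CO2Me cis to C6)
Conditions: CO (1 atm), MeOH, Pd(OAc)2 (cat.), dppf, Et3N, DMF, 60 °C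
Reagents that add atoms: carbon monoxide, [C-]#[O+]; methanol, CO
Why: Palladium-catalysed methoxycarbonylation of the enol triflate proceeds with retention of alkene geometry, so the ester carbon should end up cis to C6 as the aldehyde carbon is in the target.

Step 11
Reactants: 20 methyl (Z)-enoate
Product: 21 (Z)-allylic alcohol (C7=Cx(CH3)CH2OH, CH2OH cis to C6)
Conditions: DIBAL-H, CH2Cl2, −78 → 0 °C; Rochelle salt
Reagents that add atoms: none
Why: DIBAL-H should reduce the hindered enoate 1,2 to the allylic alcohol and leave the acetal and silyl ethers alone.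

Step 12
Reactants: 21 (Z)-allylic alcohol
Product: 22 bis-TBS ether with the dioxolane still in place
Conditions: TBSCl, imidazole, DMF, rt
Reagents that add atoms: tert-butyldimethylsilyl chloride, CC(C)(C)[Si](C)(C)Cl
Why: Standard silylation of the primary allylic alcohol.

Step 13
Reactants: 22 bis-TBS ether ketal
Product: 23 methyl ketone (C4 arm CH2CH2COCH3)
Conditions: PPTS (cat.), acetone/H2O (10:1), 45 °C
Reagents that add atoms: water, O
Why: PPTS-catalysed acetal hydrolysis should free the methyl ketone under conditions that primary TBS ethers and the hindered tertiary TES ether tolerate.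

Step 14
Reactants: 23 methyl ketone
Product: 24 terminal trimethylsilyl enol ether
Conditions: LDA, TMSCl, THF, −78 °C
Reagents that add atoms: chlorotrimethylsilane, C[Si](C)(C)Cl
Why: Kinetic deprotonation of the methyl ketone with LDA at −78 °C with in situ silylation should give the terminal (less substituted) silyl enol ether.

Step 15
Reactants: 24 terminal trimethylsilyl enol ether
Product: 25 α-hydroxy ketone (C4 arm CH2CH2COCH2OH)
Conditions: OsO4 (2 mol%), NMO, acetone/H2O, 0 °C
Reagents that add atoms: N-methylmorpholine N-oxide, C[N+]1([O-])CCOCC1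
Why: Osmium-catalysed dihydroxylation should take the electron-rich, unhindered silyl enol ether and not the crowded tetrasubstituted alkene, and loss of silanol from the adduct gives the α-hydroxy ketone.

Step 16
Reactants: 25 α-hydroxy ketone
Product: 26 α-(triethylsilyloxy) ketone
Conditions: TESCl, imidazole, CH2Cl2, 0 °C
Reagents that add atoms: chlorotriethylsilane, CC[Si](CC)(CC)Cl
Why: Silylation of the primary alcohol; a TES ether is chosen because it offers no C–H or O–Si bond within 1,5 reach of the later carbene and can be removed in the presence of TBS ethers.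

Step 17
Reactants: 26 α-(triethylsilyloxy) ketone
Product: 27 chloroalkene (C4 arm CH2CH2C(CH2OSiEt3)=CHCl, E/Z mixture)
Conditions: Ph3P(CH2Cl)Cl, NaHMDS, THF, −78 → 0 °C; then 26, → rt
Reagents that add atoms: (chloromethyl)triphenylphosphonium chloride, [Cl-].ClC[P+](c1ccccc1)(c1ccccc1)c1ccccc1
Why: Wittig chloromethylenation of the activated α-silyloxy ketone should give the 1-chloroalkene as an E/Z mixture, which is used as such since both isomers lead to the same carbene.

Step 18
Reactants: 27 chloroalkene
Product: 30 spiro[4.5]decene tetrakis-silyl ether (cyclopentene C1(CH2OSiEt3)=C5H closed on spiro C4; C5 on the face of the former C4–H), via chlorovinylpotassium 28 (not isolated), via alkylidene carbene 29 (not isolated)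
Conditions: KHMDS (3 equiv), Et2O, 0 °C → rt
Reagents that add atoms: none
Why: KHMDS removes the vinylic hydrogen of either chloroalkene isomer and chloride leaves from the α-chlorovinylpotassium 28 (α-elimination) to give alkylidene carbene 29, which inserts into the tertiary C4–H bond through a concerted three-centre transition state; the closest known reaction type is the base-induced alkylidene carbene 1,5 C–H insertion of 1-chloroalkenes that gives cyclopentenes with quaternary centres. The cyclopentene (C1–C5) closes by 1,5 insertion, the carbene carbon becoming C5 and bonding to C4, which becomes the spiro carbon. The new stereocentre C4 is set by retention at the inserting C–H carbon, so the trans relation of the C4 and C6 arms and the anti relation to the C10 silyloxy group made in steps 7 and 9 pass into the quaternary centre. The step needs site selectivity for C4–H, secured because it is the only C–H bond five atoms from the carbene carbon: the other carbene substituent, CH2OSiEt3, has oxygen at position 4 and silicon at position 5, so neither 1,5 C–H nor 1,5 O–Si insertion is possible, and 1,6 insertion or 1,2-alkyl shift should be much slower. The remaining groups are silyl ethers and an unactivated tetrasubstituted alkene, which the amide base should not touch.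

Step 19
Reactants: 30 spiro[4.5]decene tetrakis-silyl ether
Product: 31 cyclopentenylmethanol (C1–CH2OH free; other silyl ethers kept)
Conditions: PPTS (cat.), MeOH/CH2Cl2, 0 °C
Reagents that add atoms: none
Why: Acid-catalysed methanolysis should cleave the unhindered primary allylic TES ether much faster than the primary TBS ethers and the hindered tertiary TES ether.

Step 20
Reactants: 31 cyclopentenylmethanol
Product: 32 epoxy alcohol (C1–C5 epoxide on the cyclopentane face syn to C6)
Conditions: Ti(OiPr)4, L-(+)-DET, TBHP, 4 Å MS, CH2Cl2, −20 °C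
Reagents that add atoms: tert-butyl hydroperoxide, CC(C)(C)OO
Why: Sharpless asymmetric epoxidation acts only on the free allylic alcohol (the silylated tetrasubstituted alkene is inert) and with L-(+)-tartrate should deliver oxygen under reagent control to the cyclopentene face syn to C6, which sets the C5 carbinol configuration and prepares C1 for the later inversion.

Step 21
Reactants: 32 epoxy alcohol
Product: 33 epoxy aldehyde
Conditions: Dess–Martin periodinane, NaHCO3, CH2Cl2, 0 °C → rt
Reagents that add atoms: none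
Why: Dess–Martin oxidation of the primary epoxy alcohol should give the aldehyde, whose α-carbon is quaternary and cannot epimerise.

Step 22
Reactants: 34 prop-2-yn-1-ol; 35 5-bromo-2-methylpent-2-ene
Product: 38 (Z)-3-iodo-2-(4-methylpent-3-en-1-yl)prop-2-en-1-ol, via Grignard reagent 36 (not isolated), via alkenylmagnesium alkoxide 37 (not isolated)
Conditions: 35, Mg, Et2O; 34, CuI (10 mol%), Et2O/THF, −10 °C → rt; then I2, THF, −78 → 0 °C
Reagents that add atoms: iodine, II
Why: Copper-catalysed anti-carbomagnesiation of propargyl alcohol places the alkyl group on C2 and magnesium on C3 cis to the alkoxide in a five-membered chelate, so iodinolysis should give the Z iodoalkene with iodine cis to CH2OH.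

Step 23
Reactants: 38 (Z)-iodo allylic alcohol
Product: 39 (Z)-iodoalkene triethylsilyl ether
Conditions: TESCl, imidazole, CH2Cl2, 0 °C
Reagents that add atoms: chlorotriethylsilane, CC[Si](CC)(CC)Cl
Why: Silylation of the primary allylic alcohol as the labile TES ether that can later be removed before the TBS ethers.

Step 24
Reactants: 39 (Z)-iodoalkene triethylsilyl ether; 40 (E)-1,2-bis(tributylstannyl)ethene
Product: 41 (1E,3Z)-dienylstannane
Conditions: 40 (3 equiv), PdCl2(MeCN)2 (5 mol%), DMF, rt
Reagents that add atoms: none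
Why: Stille coupling with an excess of the distannylethene should give the mono-coupled dienylstannane with retention of both alkene geometries (1E,3Z).

Step 25
Reactants: 33 epoxy aldehyde; 41 (1E,3Z)-dienylstannane
Product: 43 epoxy dienyl carbinol (both carbinol epimers), via dienyllithium 42 (not isolated)
Conditions: 41, n-BuLi, THF, −78 °C; then 33, −78 °C
Reagents that add atoms: none
Why: Tin–lithium exchange should give the configurationally stable dienyllithium, which adds 1,2 to the non-enolisable aldehyde; the configuration of the new carbinol is irrelevant because it is oxidised next.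

Step 26
Reactants: 43 epoxy dienyl carbinol
Product: 44 epoxy dienone
Conditions: Dess–Martin periodinane, NaHCO3, CH2Cl2, 0 °C
Reagents that add atoms: none
Why: Dess–Martin oxidation of the doubly activated secondary alcohol should give the cross-conjugated epoxy dienone without opening the epoxide.

Step 27
Reactants: 44 epoxy dienone
Product: 45 alkenyl epoxide (Cb=CH2 installed; triene complete)
Conditions: Ph3PCH3Br, KHMDS, THF, 0 °C; then 44, −78 → 0 °C
Reagents that add atoms: methyltriphenylphosphonium bromide, [Br-].C[P+](c1ccccc1)(c1ccccc1)c1ccccc1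
Why: Wittig methylenation of the ketone, which has no α-hydrogen on the ring side, should give the 2-substituted alkenyl epoxide.

Step 28
Reactants: 45 alkenyl epoxide
Product: 46 homoallylic alcohol (C1–H; triene unit cis to C5–OH)
Conditions: Pd2(dba)3·CHCl3 (5 mol%), n-Bu3P (20 mol%), HCO2H, Et3N, dioxane, rt
Reagents that add atoms: none
Why: Palladium-catalysed hydrogenolysis of the alkenyl epoxide with formate (Tsuji-type): Pd(0) ionises the allylic C1–O bond with inversion and the hydride formed by decarboxylation is delivered from palladium to the more substituted terminus C1, so hydrogen should enter anti to the former C–O bond and leave the triene unit cis to the C5 hydroxyl (sets C1), while the cross-conjugated dienyl group on the central carbon keeps the allyl unit from migrating.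

Step 29
Reactants: 46 homoallylic alcohol
Product: 47 diol (side-chain CH2OH and C5–OH free)
Conditions: PPTS (cat.), MeOH/CH2Cl2, 0 °C
Reagents that add atoms: none
Why: Acid-catalysed methanolysis should again remove only the primary allylic TES ether.

Step 30
Reactants: 47 diol
Product: 48 side-chain monoacetate
Conditions: Ac2O, pyridine, CH2Cl2, 0 °C
Reagents that add atoms: acetic anhydride, CC(=O)OC(C)=O
Why: Acetylation without DMAP should take the unhindered primary allylic alcohol and leave the neopentyl-type secondary C5 alcohol.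

Step 31
Reactants: 48 side-chain monoacetate
Product: 49 tetraol monoacetate
Conditions: HF·pyridine, pyridine, THF, 0 °C → rt
Reagents that add atoms: none
Why: Buffered HF·pyridine should cleave both primary TBS ethers and the tertiary TES ether without touching the allylic acetate or the triene.

Step 32
Reactants: 49 tetraol monoacetate
Product: 50 CNP0205332.1
Conditions: MnO2, CH2Cl2, rt
Reagents that add atoms: none
Why: Manganese dioxide oxidises only allylic alcohols, so the primary alcohol on the tetrasubstituted alkene should give the enal with retention of alkene geometry while the saturated primary, the homoallylic secondary and the tertiary alcohols stay.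

**Compound list**

1 | 4-methylanisole | COc1ccc(C)cc1 | starting material
2 | 1-methoxy-4-methylcyclohexa-1,4-diene | COC1=CCC(C)=CC1 | intermediate
3 | 8-methyl-1,4-dioxaspiro[4.5]dec-7-ene | CC1=CCC2(CC1)OCCO2 | intermediate
4 | (1R,6S)-6-methyl-7-oxabicyclo[4.1.0]heptan-3-one ethylene acetal (methyl-bearing epoxide carbon S) | C[C@]12CCC3(OCCO3)C[C@H]1O2 | intermediate
5 | (8S)-8-methyl-7-(phenylselanyl)-1,4-dioxaspiro[4.5]decan-8-ol, PhSe trans to OH | C[C@]1(O)CCC2(OCCO2)C[C@@H]1[Se]c1ccccc1 | intermediate
6 | selenoxide of 5 | C[C@]1(O)CCC2(OCCO2)C[C@@H]1[Se](=O)c1ccccc1 | intermediate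
7 | (S)-8-methyl-1,4-dioxaspiro[4.5]dec-6-en-8-ol | O[C@]1(C)C=CC2(OCCO2)CC1 | intermediate
8 | (S)-4-hydroxy-4-methylcyclohex-2-en-1-one | O=C1C=C[C@@](C)(O)CC1 | intermediate
9 | (S)-4-methyl-4-(triethylsilyloxy)cyclohex-2-en-1-one | O=C1C=C[C@@](C)(O[Si](CC)(CC)CC)CC1 | intermediate
10 | 2-(2-bromoethyl)-2-methyl-1,3-dioxolane | CC1(CCBr)OCCO1 | starting material
11 | [2-(2-methyl-1,3-dioxolan-2-yl)ethyl]magnesium bromide | CC1(CC[Mg]Br)OCCO1 | intermediate
12 | bromomagnesium C6=C7 enolate of the conjugate adduct (ketal arm on C4 anti to OSiEt3) | CC1(CC[C@H]2C=C(O[Mg]Br)CC[C@]2(C)O[Si](CC)(CC)CC)OCCO1 | intermediate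
13 | (3S,4S)-4-methyl-3-[2-(2-methyl-1,3-dioxolan-2-yl)ethyl]-4-(triethylsilyloxy)cyclohex-1-en-1-yl trifluoromethanesulfonate | CC1(CC[C@H]2C=C(OS(=O)(=O)C(F)(F)F)CC[C@]2(C)O[Si](CC)(CC)CC)OCCO1 | intermediate
14 | 2-ethoxydiene (13 with OTf replaced by C(OEt)=CH2) | CC1(CC[C@H]2C=C(C(=C)OCC)CC[C@]2(C)O[Si](CC)(CC)CC)OCCO1 | intermediate
15 | 1-[(3S,4S)-4-methyl-3-[2-(2-methyl-1,3-dioxolan-2-yl)ethyl]-4-(triethylsilyloxy)cyclohex-1-en-1-yl]ethan-1-one | CC1(CC[C@H]2C=C(C(C)=O)CC[C@]2(C)O[Si](CC)(CC)CC)OCCO1 | intermediate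
16 | (3-bromopropoxy)(tert-butyl)dimethylsilane | BrCCCO[Si](C)(C)C(C)(C)C | starting material
17 | [3-(tert-butyldimethylsilyloxy)propyl]magnesium bromide | Br[Mg]CCCO[Si](C)(C)C(C)(C)C | intermediate
18 | bromomagnesium (Z)-enolate C7=Cx(CH3)OMgBr, O cis to C6, C6 arm trans to C4 arm | CC1(CC[C@H]2[C@H](CCCO[Si](C)(C)C(C)(C)C)/C(=C(/C)O[Mg]Br)CC[C@]2(C)O[Si](CC)(CC)CC)OCCO1 | intermediate
19 | (Z)-enol triflate C7=Cx(CH3)OTf, OTf cis to C6; C4 ketal arm and C6 3-(TBSO)propyl arm trans; C10 Me/OSiEt3 | CC1(CC[C@H]2[C@H](CCCO[Si](C)(C)C(C)(C)C)/C(=C(/C)OS(=O)(=O)C(F)(F)F)CC[C@]2(C)O[Si](CC)(CC)CC)OCCO1 | intermediate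
20 | methyl (Z)-2-(cyclohexylidene)propanoate derivative of 19 (CO2Me in place of OTf, cis to C6) | CC1(CC[C@H]2[C@H](CCCO[Si](C)(C)C(C)(C)C)/C(=C(/C)C(=O)OC)CC[C@]2(C)O[Si](CC)(CC)CC)OCCO1 | intermediate
21 | (Z)-allylic alcohol (CH2OH in place of CO2Me) | CC1(CC[C@H]2[C@H](CCCO[Si](C)(C)C(C)(C)C)/C(=C(/C)CO)CC[C@]2(C)O[Si](CC)(CC)CC)OCCO1 | intermediate
22 | bis-TBS ether of 21 (allylic CH2OTBS), dioxolane in place | CC1(CC[C@H]2[C@H](CCCO[Si](C)(C)C(C)(C)C)/C(=C(/C)CO[Si](C)(C)C(C)(C)C)CC[C@]2(C)O[Si](CC)(CC)CC)OCCO1 | intermediate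
23 | methyl ketone (C4 arm CH2CH2COCH3) | CC(=O)CC[C@H]1[C@H](CCCO[Si](C)(C)C(C)(C)C)/C(=C(/C)CO[Si](C)(C)C(C)(C)C)CC[C@]1(C)O[Si](CC)(CC)CC | intermediate
24 | terminal trimethylsilyl enol ether of 23 | C=C(O[Si](C)(C)C)CC[C@H]1[C@H](CCCO[Si](C)(C)C(C)(C)C)/C(=C(/C)CO[Si](C)(C)C(C)(C)C)CC[C@]1(C)O[Si](CC)(CC)CC | intermediate
25 | α-hydroxy ketone (C4 arm CH2CH2COCH2OH) | OCC(=O)CC[C@H]1[C@H](CCCO[Si](C)(C)C(C)(C)C)/C(=C(/C)CO[Si](C)(C)C(C)(C)C)CC[C@]1(C)O[Si](CC)(CC)CC | intermediate
26 | α-(triethylsilyloxy) ketone (C4 arm CH2CH2COCH2OSiEt3) | CC[Si](CC)(CC)OCC(=O)CC[C@H]1[C@H](CCCO[Si](C)(C)C(C)(C)C)/C(=C(/C)CO[Si](C)(C)C(C)(C)C)CC[C@]1(C)O[Si](CC)(CC)CC | intermediate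
27 | chloroalkene, key-step precursor (C4 arm CH2CH2C(CH2OSiEt3)=CHCl, E/Z mixture) | ClC=C(CO[Si](CC)(CC)CC)CC[C@H]1[C@H](CCCO[Si](C)(C)C(C)(C)C)/C(=C(/C)CO[Si](C)(C)C(C)(C)C)CC[C@]1(C)O[Si](CC)(CC)CC | intermediate
28 | α-chlorovinylpotassium from 27 | [K]C(Cl)=C(CO[Si](CC)(CC)CC)CC[C@H]1[C@H](CCCO[Si](C)(C)C(C)(C)C)/C(=C(/C)CO[Si](C)(C)C(C)(C)C)CC[C@]1(C)O[Si](CC)(CC)CC | intermediate
29 | alkylidene carbene | [C]=C(CO[Si](CC)(CC)CC)CC[C@H]1[C@H](CCCO[Si](C)(C)C(C)(C)C)/C(=C(/C)CO[Si](C)(C)C(C)(C)C)CC[C@]1(C)O[Si](CC)(CC)CC | intermediate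
30 | spiro[4.5]decene, key-step product (cyclopentene C1(CH2OSiEt3)=C5H on spiro C4; C6 3-(TBSO)propyl; C7=Cx(CH3)CH2OTBS; C10 Me/OSiEt3) | C1(CO[Si](CC)(CC)CC)CC[C@]2([C@H](CCCO[Si](C)(C)C(C)(C)C)/C(=C(/C)CO[Si](C)(C)C(C)(C)C)CC[C@]2(C)O[Si](CC)(CC)CC)C=1 | intermediate
31 | cyclopentenylmethanol (C1–CH2OH) | C1(CO)CC[C@]2([C@H](CCCO[Si](C)(C)C(C)(C)C)/C(=C(/C)CO[Si](C)(C)C(C)(C)C)CC[C@]2(C)O[Si](CC)(CC)CC)C=1 | intermediate
32 | epoxy alcohol (C1–C5 epoxide syn to C6) | OC[C@@]12CC[C@]3([C@H](CCCO[Si](C)(C)C(C)(C)C)/C(=C(/C)CO[Si](C)(C)C(C)(C)C)CC[C@]3(C)O[Si](CC)(CC)CC)[C@@H]1O2 | intermediate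
33 | epoxy aldehyde | O=C[C@@]12CC[C@]3([C@H](CCCO[Si](C)(C)C(C)(C)C)/C(=C(/C)CO[Si](C)(C)C(C)(C)C)CC[C@]3(C)O[Si](CC)(CC)CC)[C@@H]1O2 | intermediate
34 | prop-2-yn-1-ol | C#CCO | starting material
35 | 5-bromo-2-methylpent-2-ene | CC(C)=CCCBr | starting material
36 | (4-methylpent-3-en-1-yl)magnesium bromide | CC(C)=CCC[Mg]Br | intermediate
37 | cyclic (Z)-alkenylmagnesium alkoxide (five-membered O–Mg–C chelate) | CC(C)=CCCC1=C[Mg]OC1 | intermediate
38 | (Z)-3-iodo-2-(4-methylpent-3-en-1-yl)prop-2-en-1-ol | I/C=C(/CCC=C(C)C)CO | intermediate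
39 | triethylsilyl ether of 38 | I/C=C(/CCC=C(C)C)CO[Si](CC)(CC)CC | intermediate
40 | (E)-1,2-bis(tributylstannyl)ethene | CCCC[Sn](CCCC)(CCCC)/C=C/[Sn](CCCC)(CCCC)CCCC | starting material
41 | (1E,3Z)-dienylstannane Bu3SnCH=CH–CH=C(CH2OSiEt3)(CH2CH2CH=CMe2) | CCCC[Sn](CCCC)(CCCC)/C=C/C=C(/CCC=C(C)C)CO[Si](CC)(CC)CC | intermediate
42 | (1E,3Z)-dienyllithium | [Li]/C=C/C=C(/CCC=C(C)C)CO[Si](CC)(CC)CC | intermediate
43 | epoxy dienyl carbinol (both carbinol epimers) | OC(/C=C/C=C(/CCC=C(C)C)CO[Si](CC)(CC)CC)[C@@]12CC[C@]3([C@H](CCCO[Si](C)(C)C(C)(C)C)/C(=C(/C)CO[Si](C)(C)C(C)(C)C)CC[C@]3(C)O[Si](CC)(CC)CC)[C@@H]1O2 | intermediate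
44 | epoxy dienone | O=C(/C=C/C=C(/CCC=C(C)C)CO[Si](CC)(CC)CC)[C@@]12CC[C@]3([C@H](CCCO[Si](C)(C)C(C)(C)C)/C(=C(/C)CO[Si](C)(C)C(C)(C)C)CC[C@]3(C)O[Si](CC)(CC)CC)[C@@H]1O2 | intermediate
45 | alkenyl epoxide with the complete triene (Cb=CH2) | C=C(/C=C/C=C(/CCC=C(C)C)CO[Si](CC)(CC)CC)[C@@]12CC[C@]3([C@H](CCCO[Si](C)(C)C(C)(C)C)/C(=C(/C)CO[Si](C)(C)C(C)(C)C)CC[C@]3(C)O[Si](CC)(CC)CC)[C@@H]1O2 | intermediate
46 | homoallylic alcohol (C1–H, triene unit cis to C5–OH), fully silylated elsewhere | C=C(/C=C/C=C(/CCC=C(C)C)CO[Si](CC)(CC)CC)[C@@H]1CC[C@]2([C@H](CCCO[Si](C)(C)C(C)(C)C)/C(=C(/C)CO[Si](C)(C)C(C)(C)C)CC[C@]2(C)O[Si](CC)(CC)CC)[C@@H]1O | intermediate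
47 | diol (side-chain CH2OH and C5–OH) | C=C(/C=C/C=C(/CCC=C(C)C)CO)[C@@H]1CC[C@]2([C@H](CCCO[Si](C)(C)C(C)(C)C)/C(=C(/C)CO[Si](C)(C)C(C)(C)C)CC[C@]2(C)O[Si](CC)(CC)CC)[C@@H]1O | intermediate
48 | side-chain monoacetate | C=C(/C=C/C=C(/CCC=C(C)C)COC(C)=O)[C@@H]1CC[C@]2([C@H](CCCO[Si](C)(C)C(C)(C)C)/C(=C(/C)CO[Si](C)(C)C(C)(C)C)CC[C@]2(C)O[Si](CC)(CC)CC)[C@@H]1O | intermediate
49 | tetraol monoacetate (allylic CH2OH on Cx) | C=C(/C=C/C=C(/CCC=C(C)C)COC(C)=O)[C@@H]1CC[C@]2([C@H](CCCO)/C(=C(/C)CO)CC[C@]2(C)O)[C@@H]1O | intermediate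
50 | CNP0205332.1 | C=C(/C=C/C=C(/CCC=C(C)C)COC(C)=O)[C@@H]1CC[C@]2([C@H](CCCO)/C(=C(/C)C=O)CC[C@]2(C)O)[C@@H]1O | target

**Step count**

Total: 32 steps. Longest linear sequence: 29 steps (steps 1–21 and 25–32); steps 22–24 make the dienylstannane.

**Three steps most likely to fail**

1. Step 18. The α-elimination of the hindered chloroalkene may be slow, and the potassium carbenoid may be lost by protonation or by attack of amide before it reaches the crowded, inductively deactivated C4–H bond. The fallback changes the carbene precursor and uses no amide base at the insertion stage. It sets out from ketone 26 and leaves out step 17. Lithiated trimethylsilyldiazomethane (TMSCHN2, n-BuLi, THF, −78 °C → rt) adds to the carbonyl group, and Peterson-type loss of silanolate gives the diazoalkene F1. This loses dinitrogen to the same alkylidene carbene 29, which inserts as before, and the fallback comes back to the route at 30.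

2. Step 9. Conjugate addition to the β-carbon flanked by the C4 arm and the axial silyloxy group may be slow, so that 1,2-addition or enolisation of the acetyl group takes over; or the enolate may form as a mixture of geometric isomers, so that the alkene geometry is lost on triflation. The fallback brings in the C6 arm by enolate alkylation and makes the alkene by olefination. It sets out from enone 9. The magnesium enolate 12 from the copper-catalysed addition of 11 is alkylated with allyl bromide (HMPA, −78 → 0 °C) anti to the C4 arm to give the trans allyl ketone F2. Hydroboration (9-BBN; then H2O2, NaOH) gives the hydroxypropyl ketone F3, and TBSCl with imidazole gives the silyl ether ketone F4. Horner–Wadsworth–Emmons reaction with triethyl 2-phosphonopropionate (NaH, THF, reflux) and separation of the geometric isomers give the ethyl (Z)-enoate F5. DIBAL-H reduction of F5 comes back to the route at 21.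

3. Step 28. The hydride may be transferred from palladium to the CH2 terminus of the allyl unit, giving the conjugated tetrasubstituted triene, or β-hydride elimination may give a dienol instead of delivery to C1. The fallback opens the epoxy ketone reductively and then methylenates. It sets out from epoxy dienone 44. SmI2 (THF/MeOH, −90 °C) cleaves the Cα–O bond, and protonation of the samarium enolate on the face away from the C5 alkoxide should give the cis β-hydroxy dienone F6. Takai–Lombardo methylenation of F6 (Zn, CH2Br2, TiCl4, THF), which needs no base, comes back to the route at 46.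

**Further compounds**

F1 | step 18 | diazoalkene from 26 (C4 arm CH2CH2C(CH2OSiEt3)=C=N2) | [N-]=[N+]=C=C(CO[Si](CC)(CC)CC)CC[C@H]1[C@H](CCCO[Si](C)(C)C(C)(C)C)/C(=C(/C)CO[Si](C)(C)C(C)(C)C)CC[C@]1(C)O[Si](CC)(CC)CC
F2 | step 9 | trans allyl ketone (C6 allyl trans to the C4 ketal arm, C7 ketone) | CC1(CC[C@H]2[C@H](CC=C)C(=O)CC[C@]2(C)O[Si](CC)(CC)CC)OCCO1
F3 | step 9 | hydroxypropyl ketone | CC1(CC[C@H]2[C@H](CCCO)C(=O)CC[C@]2(C)O[Si](CC)(CC)CC)OCCO1
F4 | step 9 | silyl ether ketone (C6 3-(TBSO)propyl) | CC1(CC[C@H]2[C@H](CCCO[Si](C)(C)C(C)(C)C)C(=O)CC[C@]2(C)O[Si](CC)(CC)CC)OCCO1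
F5 | step 9 | ethyl (Z)-enoate (ethyl ester analogue of 20) | CC1(CC[C@H]2[C@H](CCCO[Si](C)(C)C(C)(C)C)/C(=C(/C)C(=O)OCC)CC[C@]2(C)O[Si](CC)(CC)CC)OCCO1
F6 | step 28 | cis β-hydroxy dienone (C1–H, acyl group cis to C5–OH) | O=C(/C=C/C=C(/CCC=C(C)C)CO[Si](CC)(CC)CC)[C@@H]1CC[C@]2([C@H](CCCO[Si](C)(C)C(C)(C)C)/C(=C(/C)CO[Si](C)(C)C(C)(C)C)CC[C@]2(C)O[Si](CC)(CC)CC)[C@@H]1O
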